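**Retrosynthetic overview**
- Shanciguol ⇐ global hydrogenolysis of its penta-benzyl ether; each ArCH2–Ar link ⇐ deoxygenation of a diaryl carbinol made from an aryl aldehyde and 4-(benzyloxy)phenylmagnesium bromide.
- The dialdehyde ⇐ a symmetric dimethyl 4,6-dihydroxyisophthalate carrying the phenethyl chain at C2, so both ester handles sit exactly where the benzyl groups must go.
- Central ring (the only ring formed) ⇐ aromatisation of a cyclohexane-1,3-dione diester, built by intermolecular Michael addition of methyl acetoacetate to an alkylidene malonate followed by Claisen ring closure.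
- Alkylidene malonate ⇐ Knoevenagel condensation of 3-[3-(benzyloxy)phenyl]propanal with dimethyl malonate; the aldehyde comes from 3-(3-hydroxyphenyl)propanoic acid.
- Both outer ring types are bought; all five phenols travel as benzyl ethers and are released in the last step.

Assumption: the target has no stereocentre and no stereogenic double bond, so it is achiral and no asymmetric step is needed.

**Route**

Step 1
Reactants: 1 3-(3-hydroxyphenyl)propanoic acid
Product: 2 benzyl 3-[3-(benzyloxy)phenyl]propanoate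
Conditions: BnBr (2.3 equiv), K2CO3 (3 equiv), DMF, 60 °C
Reagents that add atoms: benzyl bromide, BrCc1ccccc1
Why: Williamson O-alkylation of the phenoxide and carboxylate in one pot protects the phenol as a base-stable benzyl ether and gives a reducible ester.

Step 2
Reactants: 2 benzyl 3-[3-(benzyloxy)phenyl]propanoate
Product: 3 3-[3-(benzyloxy)phenyl]propan-1-ol
Conditions: LiAlH4 (1.2 equiv), THF, 0 °C to rt; Fieser work-up
Reagents that add atoms: none
Why: Hydride reduction of an unhindered ester to the primary alcohol is dependable and leaves the aryl benzyl ether untouched.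

Step 3
Reactants: 3 3-[3-(benzyloxy)phenyl]propan-1-ol
Product: 4 3-[3-(benzyloxy)phenyl]propanal
Conditions: TEMPO (10 mol %), PhI(OAc)2 (1.1 equiv), CH2Cl2, rt
Reagents that add atoms: none
Why: The TEMPO/oxoammonium oxidation stops cleanly at the aldehyde for primary alcohols and does not touch the benzyl ether.

Step 4
Reactants: 4 3-[3-(benzyloxy)phenyl]propanal; 5 dimethyl malonate
Product: 6 dimethyl 2-{3-[3-(benzyloxy)phenyl]propylidene}propanedioate
Conditions: piperidine (10 mol %), AcOH (10 mol %), toluene, reflux, Dean–Stark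
Reagents that add atoms: none
Why: Knoevenagel condensation (aldol addition then dehydration) driven by water removal gives the doubly activated Michael acceptor; any β,γ-isomer re-equilibrates through the same dienolate in step 5.

Step 5
Reactants: 6 dimethyl 2-{3-[3-(benzyloxy)phenyl]propylidene}propanedioate; 7 methyl acetoacetate
Product: 9 dimethyl 2-{2-[3-(benzyloxy)phenyl]ethyl}-4,6-dioxocyclohexane-1,3-dicarboxylate, via acyclic Michael adduct 8 (not isolated)
Conditions: NaOMe (1.0 equiv), MeOH, 0 °C to rt; then NaOMe (1.2 equiv), reflux; cold 1 M HCl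
Reagents that add atoms: none
Why: Intermolecular Michael addition of the acetoacetate enolate joins the two fragments, then Claisen condensation of the acetyl CH3 onto a malonate ester (Vorländer dihydroresorcinol synthesis) closes the ring, driven by the stable 1,3-dione enolate; the sp3 stereocentres are uncontrolled and erased in step 6.

Step 6
Reactants: 9 dimethyl 2-{2-[3-(benzyloxy)phenyl]ethyl}-4,6-dioxocyclohexane-1,3-dicarboxylate
Product: 10 dimethyl 2-{2-[3-(benzyloxy)phenyl]ethyl}-4,6-dihydroxybenzene-1,3-dicarboxylate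
Conditions: DDQ (1.05 equiv), 1,4-dioxane, rt to 60 °C
Reagents that add atoms: none
Why: The bis-enol of 9 is a cyclohexa-1,4-diene, so DDQ dehydrogenation removes one H2 and aromatises it to the doubly hydrogen-bonded dihydroxyisophthalate, while a simple aryl benzyl ether is inert to DDQ.

Step 7
Reactants: 10 dimethyl 2-{2-[3-(benzyloxy)phenyl]ethyl}-4,6-dihydroxybenzene-1,3-dicarboxylate
Product: 11 dimethyl 4,6-bis(benzyloxy)-2-{2-[3-(benzyloxy)phenyl]ethyl}benzene-1,3-dicarboxylate
Conditions: BnBr (2.5 equiv), K2CO3 (3 equiv), Bu4NI (cat.), DMF, 60 °C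
Reagents that add atoms: benzyl bromide, BrCc1ccccc1
Why: Williamson etherification of the two salicylate-type phenols in DMF gives O-benzylation and protects them for the hydride and Grignard steps.

Step 8
Reactants: 11 dimethyl 4,6-bis(benzyloxy)-2-{2-[3-(benzyloxy)phenyl]ethyl}benzene-1,3-dicarboxylate
Product: 12 [4,6-bis(benzyloxy)-2-{2-[3-(benzyloxy)phenyl]ethyl}-1,3-phenylene]dimethanol
Conditions: LiAlH4 (2.5 equiv), THF, 0 °C to rt; Fieser work-up (no acid)
Reagents that add atoms: none
Why: LiAlH4 reduces even ortho,ortho-disubstituted benzoates to benzylic alcohols, and the basic work-up protects the acid-labile 2,4-dialkoxybenzyl alcohols.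

Step 9
Reactants: 12 [4,6-bis(benzyloxy)-2-{2-[3-(benzyloxy)phenyl]ethyl}-1,3-phenylene]dimethanol
Product: 13 4,6-bis(benzyloxy)-2-{2-[3-(benzyloxy)phenyl]ethyl}benzene-1,3-dicarbaldehyde
Conditions: activated MnO2 (20 equiv), CH2Cl2, rt
Reagents that add atoms: none
Why: MnO2 oxidation is selective for benzylic alcohols under neutral conditions and stops at the aldehyde.

Step 10
Reactants: 13 4,6-bis(benzyloxy)-2-{2-[3-(benzyloxy)phenyl]ethyl}benzene-1,3-dicarbaldehyde; 14 1-(benzyloxy)-4-bromobenzene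
Product: 16 [4,6-bis(benzyloxy)-2-{2-[3-(benzyloxy)phenyl]ethyl}-1,3-phenylene]bis{[4-(benzyloxy)phenyl]methanol}, via 4-(benzyloxy)phenylmagnesium bromide 15 (not isolated)
Conditions: 14 (3.2 equiv), Mg, THF, reflux; then 13, 0 °C to rt; aq NH4Cl
Reagents that add atoms: none
Why: Grignard addition of an aryl nucleophile without β-hydrogens to the two aldehydes gives the bis(diaryl carbinol); the two new stereocentres form without control (dl/meso mixture) and are removed in step 11.

Step 11
Reactants: 16 [4,6-bis(benzyloxy)-2-{2-[3-(benzyloxy)phenyl]ethyl}-1,3-phenylene]bis{[4-(benzyloxy)phenyl]methanol}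
Product: 17 1,5-bis(benzyloxy)-2,4-bis[4-(benzyloxy)benzyl]-3-{2-[3-(benzyloxy)phenyl]ethyl}benzene
Conditions: Et3SiH (6 equiv), TFA (4 equiv), CH2Cl2, −10 to 0 °C
Reagents that add atoms: none
Why: Ionic hydrogenation works because the carbinols ionise readily to cations stabilised by ortho/para alkoxy groups, and excess silane traps them by hydride transfer faster than any arene can; aryl benzyl ethers survive cold dilute TFA.

Step 12
Reactants: 17 1,5-bis(benzyloxy)-2,4-bis[4-(benzyloxy)benzyl]-3-{2-[3-(benzyloxy)phenyl]ethyl}benzene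
Product: 18 shanciguol, 4,6-bis(4-hydroxybenzyl)-5-[2-(3-hydroxyphenyl)ethyl]benzene-1,3-diol
Conditions: H2 (1 atm), 10 % Pd/C, EtOAc–MeOH (1:1), rt
Reagents that add atoms: none
Why: Catalytic hydrogenolysis cleaves all five benzyl ethers under neutral conditions without affecting diarylmethane or bibenzyl C–C bonds.

**Compound list**
1 | 3-(3-hydroxyphenyl)propanoic acid | OC(=O)CCc1cccc(O)c1 | starting material
2 | benzyl 3-[3-(benzyloxy)phenyl]propanoate | O=C(CCc1cccc(OCc2ccccc2)c1)OCc1ccccc1 | intermediate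
3 | 3-[3-(benzyloxy)phenyl]propan-1-ol | OCCCc1cccc(OCc2ccccc2)c1 | intermediate
4 | 3-[3-(benzyloxy)phenyl]propanal | O=CCCc1cccc(OCc2ccccc2)c1 | intermediate
5 | dimethyl malonate (dimethyl propanedioate) | COC(=O)CC(=O)OC | starting material
6 | dimethyl 2-{3-[3-(benzyloxy)phenyl]propylidene}propanedioate | COC(=O)C(=CCCc1cccc(OCc2ccccc2)c1)C(=O)OC | intermediate
7 | methyl acetoacetate (methyl 3-oxobutanoate) | CC(=O)CC(=O)OC | starting material
8 | trimethyl 2-{2-[3-(benzyloxy)phenyl]ethyl}-4-oxopentane-1,1,3-tricarboxylate (acyclic Michael adduct, diastereomer mixture, not isolated) | COC(=O)C(C(=O)OC)C(CCc1cccc(OCc2ccccc2)c1)C(C(C)=O)C(=O)OC | intermediate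
9 | dimethyl 2-{2-[3-(benzyloxy)phenyl]ethyl}-4,6-dioxocyclohexane-1,3-dicarboxylate (drawn as diketo form; enol tautomers, stereoisomer mixture) | COC(=O)C1C(=O)CC(=O)C(C(=O)OC)C1CCc1cccc(OCc2ccccc2)c1 | intermediate
10 | dimethyl 2-{2-[3-(benzyloxy)phenyl]ethyl}-4,6-dihydroxybenzene-1,3-dicarboxylate | COC(=O)c1c(O)cc(O)c(C(=O)OC)c1CCc1cccc(OCc2ccccc2)c1 | intermediate
11 | dimethyl 4,6-bis(benzyloxy)-2-{2-[3-(benzyloxy)phenyl]ethyl}benzene-1,3-dicarboxylate | COC(=O)c1c(OCc2ccccc2)cc(OCc2ccccc2)c(C(=O)OC)c1CCc1cccc(OCc2ccccc2)c1 | intermediate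
12 | [4,6-bis(benzyloxy)-2-{2-[3-(benzyloxy)phenyl]ethyl}-1,3-phenylene]dimethanol | OCc1c(OCc2ccccc2)cc(OCc2ccccc2)c(CO)c1CCc1cccc(OCc2ccccc2)c1 | intermediate
13 | 4,6-bis(benzyloxy)-2-{2-[3-(benzyloxy)phenyl]ethyl}benzene-1,3-dicarbaldehyde | O=Cc1c(OCc2ccccc2)cc(OCc2ccccc2)c(C=O)c1CCc1cccc(OCc2ccccc2)c1 | intermediate
14 | 1-(benzyloxy)-4-bromobenzene | Brc1ccc(OCc2ccccc2)cc1 | starting material
15 | 4-(benzyloxy)phenylmagnesium bromide (not isolated) | Br[Mg]c1ccc(OCc2ccccc2)cc1 | intermediate
16 | [4,6-bis(benzyloxy)-2-{2-[3-(benzyloxy)phenyl]ethyl}-1,3-phenylene]bis{[4-(benzyloxy)phenyl]methanol} (dl/meso mixture) | OC(c1ccc(OCc2ccccc2)cc1)c1c(OCc2ccccc2)cc(OCc2ccccc2)c(C(O)c2ccc(OCc3ccccc3)cc2)c1CCc1cccc(OCc2ccccc2)c1 | intermediate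
17 | 1,5-bis(benzyloxy)-2,4-bis[4-(benzyloxy)benzyl]-3-{2-[3-(benzyloxy)phenyl]ethyl}benzene | C(c1ccc(OCc2ccccc2)cc1)c1c(OCc2ccccc2)cc(OCc2ccccc2)c(Cc2ccc(OCc3ccccc3)cc2)c1CCc1cccc(OCc2ccccc2)c1 | intermediate
18 | shanciguol, 4,6-bis(4-hydroxybenzyl)-5-[2-(3-hydroxyphenyl)ethyl]benzene-1,3-diol (achiral) | Oc1ccc(Cc2c(O)cc(O)c(Cc3ccc(O)cc3)c2CCc2cccc(O)c2)cc1 | target

**Totals**
Total steps: 12. Longest linear sequence: 12 steps (1 to 18); compounds 5, 7 and 14 are bought.

**Three steps most likely to fail**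

Step 5 (Michael–Claisen to the diester dione). The risk is retro-Michael scrambling of adduct 8 and slow Claisen closure because two more acidic C–H sites compete with the acetyl CH3. The fallback sets out from 4 and comes back at 11. Wittig olefination of 4 with 1-(triphenylphosphoranylidene)propan-2-one (toluene, 80 °C) gives (E)-6-[3-(benzyloxy)phenyl]hex-3-en-2-one F1. Dimethyl malonate 5 with NaOMe in MeOH adds in a Michael reaction to give dimethyl 2-{1-[3-(benzyloxy)phenyl]-5-oxohexan-3-yl}propanedioate F2, which closes in the same pot by Claisen condensation to methyl 6-{2-[3-(benzyloxy)phenyl]ethyl}-2,4-dioxocyclohexane-1-carboxylate F3. This is the standard 5-alkylresorcinol ring synthesis and has no second acidic site to compete. DDQ aromatises F3 to methyl 2,4-dihydroxy-6-{2-[3-(benzyloxy)phenyl]ethyl}benzoate F4, and BnBr/K2CO3 gives methyl 2,4-bis(benzyloxy)-6-{2-[3-(benzyloxy)phenyl]ethyl}benzoate F5. NBS in MeCN at 0 °C should brominate the position para to one benzyloxy group and ortho to the other (the site between the two benzyloxy groups is shielded) to give methyl 4,6-bis(benzyloxy)-3-bromo-2-{2-[3-(benzyloxy)phenyl]ethyl}benzoate F6. Pd-catalysed methoxycarbonylation (CO 5 bar, Pd(OAc)2/Xantphos, Et3N, MeOH–toluene, 100 °C) then gives 11.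

Step 6 (DDQ aromatisation). The risk is incomplete or over-oxidation of the enol-rich diester. The fallback sets out from 9 and comes back at 10, and replaces hydride abstraction by halogenation–dehydrohalogenation. NBS (1.0 equiv, CH2Cl2, 0 °C) brominates the carbon between the two ketones to give dimethyl 5-bromo-2-{2-[3-(benzyloxy)phenyl]ethyl}-4,6-dioxocyclohexane-1,3-dicarboxylate F7. Et3N in DMF (rt to 60 °C) then expels HBr through the dienol and gives 10.

Step 11 (ionic hydrogenation). The risk is that the benzhydryl cation alkylates the tethered 3-benzyloxyphenyl ring to form a seven-membered ring, or that TFA partly cleaves benzyl ethers. The fallback sets out from 16 and comes back at 18, avoiding free carbocations. Compound 16 is hydrogenated directly (H2 3 bar, Pd(OH)2/C, EtOAc–MeOH, 1 % AcOH), so the electron-rich doubly benzylic C–OH bonds are hydrogenolysed together with the five benzyl ethers. It bypasses 17 and makes no new compound (F0).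

**Further compounds**
F1 | step 5 | (E)-6-[3-(benzyloxy)phenyl]hex-3-en-2-one | CC(=O)/C=C/CCc1cccc(OCc2ccccc2)c1
F2 | step 5 | dimethyl 2-{1-[3-(benzyloxy)phenyl]-5-oxohexan-3-yl}propanedioate | COC(=O)C(C(=O)OC)C(CCc1cccc(OCc2ccccc2)c1)CC(C)=O
F3 | step 5 | methyl 6-{2-[3-(benzyloxy)phenyl]ethyl}-2,4-dioxocyclohexane-1-carboxylate | COC(=O)C1C(=O)CC(=O)CC1CCc1cccc(OCc2ccccc2)c1
F4 | step 5 | methyl 2,4-dihydroxy-6-{2-[3-(benzyloxy)phenyl]ethyl}benzoate | COC(=O)c1c(O)cc(O)cc1CCc1cccc(OCc2ccccc2)c1
F5 | step 5 | methyl 2,4-bis(benzyloxy)-6-{2-[3-(benzyloxy)phenyl]ethyl}benzoate | COC(=O)c1c(OCc2ccccc2)cc(OCc2ccccc2)cc1CCc1cccc(OCc2ccccc2)c1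
F6 | step 5 | methyl 4,6-bis(benzyloxy)-3-bromo-2-{2-[3-(benzyloxy)phenyl]ethyl}benzoate | COC(=O)c1c(OCc2ccccc2)cc(OCc2ccccc2)c(Br)c1CCc1cccc(OCc2ccccc2)c1
F7 | step 6 | dimethyl 5-bromo-2-{2-[3-(benzyloxy)phenyl]ethyl}-4,6-dioxocyclohexane-1,3-dicarboxylate | COC(=O)C1C(=O)C(Br)C(=O)C(C(=O)OC)C1CCc1cccc(OCc2ccccc2)c1
F0 | step 11 | none | none
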